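**Assumptions:** The SMILES encodes (2R, 9'R, 3'E, 7'E), and that is the target built here. Atom-donating reagents (ylide, allyl‑MgBr, 2‑methyl‑2‑butene, CO/MeOH, AlMe3) are listed under each step and not numbered.

## Retrosynthetic overview

1. Target 19 ⇐ bis-silyl ether 18 (global desilylation) ⇐ B‑alkyl Suzuki–Miyaura union at C2'–C3' of chroman iodide 10 and vinyl iodide 17, each carrying 15 of the target's 30 non-hydrogen atoms.
2. 10 ⇐ alkenylphenol 7 by enantioselective Pd(II) Wacker-type cyclisation/methoxycarbonylation. This sets C2 and is the only ring-forming step: the pyran ring is closed onto the pre-existing benzene ring.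
3. 7 ⇐ o‑cresol (1) + 4‑bromo‑2‑methylbut‑1‑ene (3): ortho-bromination, Negishi coupling, para-oxidation to the quinone, reduction, selective O‑silylation.
4. 17 ⇐ pent‑4‑yn‑1‑ol (11): carboalumination/iodination (3'E), oxidation, E‑selective Wittig (7'E), Brown allylation (9'R), cross-metathesis to the prenyl terminus, TBS protection.

## Route

### Fragment A (chroman half)

**Step 1**
- Reactants: 1, o‑cresol (2‑methylphenol)
- Product: 2, 2‑bromo‑6‑methylphenol
- Conditions: NBS (1.0 equiv), i‑Pr2NH (10 mol %), CH2Cl2, 0 °C → rt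
- Reagents that add atoms: N‑bromosuccinimide, O=C1CCC(=O)N1Br
- Why: Amine-mediated ortho-selective electrophilic bromination of a phenol; the H‑bonded N‑bromoamine delivers Br to the free ortho position in preference to para.

**Step 2**
- Reactants: 2, 2‑bromo‑6‑methylphenol; 3, 4‑bromo‑2‑methylbut‑1‑ene (converted in situ to the zinc reagent)
- Product: 4, 2‑methyl‑6‑(3‑methylbut‑3‑en‑1‑yl)phenol
- Conditions: 3, Zn dust, LiCl, THF, 40 °C (gives RZnBr, 2.2 equiv); then 2, Pd(OAc)2 (2 mol %), SPhos (4 mol %), THF, 25–50 °C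
- Reagents that add atoms: none (both partners are numbered)
- Why: Negishi sp2–sp3 coupling; SPhos makes reductive elimination faster than β‑H elimination, and the phenol is tolerated as its zinc phenoxide.

**Step 3**
- Reactants: 4
- Product: 5, 2‑methyl‑6‑(3‑methylbut‑3‑en‑1‑yl)‑1,4‑benzoquinone
- Conditions: Fremy's salt (2.5 equiv), KH2PO4 buffer, H2O/acetone, 0 °C → rt
- Reagents that add atoms: potassium nitrosodisulfonate, [O]N(S(=O)(=O)[O-])S(=O)(=O)[O-].[K+].[K+]
- Why: Teuber oxidation of a 2,6‑dialkylphenol with a free para position gives the p‑quinone cleanly; the isolated alkene is untouched.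

**Step 4**
- Reactants: 5
- Product: 6, 2‑methyl‑6‑(3‑methylbut‑3‑en‑1‑yl)benzene‑1,4‑diol
- Conditions: Na2S2O4, EtOAc/H2O, rt, under N2 (used directly in step 5)
- Reagents that add atoms: none
- Why: Dithionite reduction of a quinone to the hydroquinone.

**Step 5**
- Reactants: 6
- Product: 7, 2‑methyl‑6‑(3‑methylbut‑3‑en‑1‑yl)‑4‑(triisopropylsilyloxy)phenol
- Conditions: TIPSCl (1.05 equiv), imidazole, DMF, 0 °C
- Reagents that add atoms: TIPSCl, CC(C)[Si](Cl)(C(C)C)C(C)C
- Why: Sterically controlled mono-silylation; the C1–OH is flanked by two ortho substituents, so the bulky silyl chloride reacts only at the unhindered C4–OH.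

**Step 6**
- Reactants: 7
- Product: 8, methyl 2‑[(2S)‑2,8‑dimethyl‑6‑(triisopropylsilyloxy)chroman‑2‑yl]acetate
- Conditions: Pd(TFA)2 (5 mol %), (S,S)‑Bn‑BOXAX (20 mol %), p‑benzoquinone (4 equiv), CO (1 atm), MeOH, rt
- Reagents that add atoms: carbon monoxide, [C-]#[O+]; methanol, CO
- Why: Enantioselective domino Wacker cyclisation/carbonylation. The chiral Pd(II)–bisoxazoline complex selects the alkene face in the 6‑exo oxypalladation and so sets C2. The resulting neopentyl-type alkyl‑Pd has no β‑H, so it inserts CO and is trapped by MeOH. The absolute sense should be confirmed experimentally; the (R,R) ligand is used if it is reversed.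

**Step 7**
- Reactants: 8
- Product: 9, 2‑[(2S)‑2,8‑dimethyl‑6‑(triisopropylsilyloxy)chroman‑2‑yl]ethan‑1‑ol
- Conditions: DIBAL‑H (2.5 equiv), CH2Cl2, −78 → 0 °C
- Reagents that add atoms: none
- Why: Hydride reduction of the ester to the primary alcohol; the aryl TIPS ether and the quaternary C2 are inert.

**Step 8**
- Reactants: 9
- Product: 10, (2S)‑2‑(2‑iodoethyl)‑2,8‑dimethyl‑6‑(triisopropylsilyloxy)chroman
- Conditions: I2, PPh3, imidazole, CH2Cl2, 0 °C → rt
- Reagents that add atoms: iodine, II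
- Why: Appel-type iodination (SN2 at the primary carbinol); the stereocentre is not involved.

### Fragment B (side-chain half)

**Step 9**
- Reactants: 11, pent‑4‑yn‑1‑ol
- Product: 12, (4E)‑5‑iodo‑4‑methylpent‑4‑en‑1‑ol
- Conditions: AlMe3 (3 equiv), Cp2ZrCl2 (0.25 equiv), CH2Cl2, 0 °C → rt; then I2, THF, −30 → 0 °C
- Reagents that add atoms: trimethylaluminium, C[Al](C)C; iodine, II
- Why: Negishi Zr‑catalysed syn‑carboalumination of the terminal alkyne, then iodinolysis with retention, gives the E trisubstituted vinyl iodide.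

**Step 10**
- Reactants: 12
- Product: 13, (4E)‑5‑iodo‑4‑methylpent‑4‑enal
- Conditions: Dess–Martin periodinane, NaHCO3, CH2Cl2, rt
- Reagents that add atoms: none
- Why: Mild oxidation of the primary alcohol to the aldehyde; the vinyl iodide is untouched.

**Step 11**
- Reactants: 13
- Product: 14, (2E,6E)‑7‑iodo‑2,6‑dimethylhepta‑2,6‑dienal
- Conditions: Ph3P=C(CH3)CHO (1.2 equiv), toluene, 90 °C
- Reagents that add atoms: 2‑(triphenylphosphoranylidene)propanal, CC(C=O)=P(c1ccccc1)(c1ccccc1)c1ccccc1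
- Why: Wittig olefination with a stabilised ylide gives the E α‑methyl enal (typically >95:5); the product enal is too hindered to react again.

**Step 12**
- Reactants: 14
- Product: 15, (4R,5E,9E)‑10‑iodo‑5,9‑dimethyldeca‑1,5,9‑trien‑4‑ol
- Conditions: (+)‑Ipc2BOMe (from (−)‑α‑pinene), allylMgBr, Et2O (forms the l‑Ipc2B‑allyl reagent); then 14, −78 °C; NaOH/H2O2 work-up
- Reagents that add atoms: allylmagnesium bromide, C=CC[Mg]Br (allyl delivered through the chiral borane)
- Why: Brown asymmetric allylboration through a closed chair transition state; the (−)‑α‑pinene-derived reagent adds allyl to the Re face of the enal and gives the R carbinol.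

**Step 13**
- Reactants: 15
- Product: 16, (5R,6E,10E)‑11‑iodo‑2,6,10‑trimethylundeca‑2,6,10‑trien‑5‑ol
- Conditions: Grubbs II (5 mol %), 2‑methyl‑2‑butene/CH2Cl2 (1:1), rt → 35 °C
- Reagents that add atoms: 2‑methylbut‑2‑ene, CC=C(C)C
- Why: Olefin cross-metathesis converts the only monosubstituted alkene to the prenyl group; the trisubstituted alkene and the vinyl iodide are unreactive toward the Ru carbene.

**Step 14**
- Reactants: 16
- Product: 17, tert‑butyl{[(5R,6E,10E)‑11‑iodo‑2,6,10‑trimethylundeca‑2,6,10‑trien‑5‑yl]oxy}dimethylsilane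
- Conditions: TBSCl, imidazole, DMAP (cat.), DMF, rt
- Reagents that add atoms: TBSCl, CC(C)(C)[Si](C)(C)Cl
- Why: Silylation of the secondary allylic alcohol; no bond to the stereocentre is broken.

### Fragment union and end-game

**Step 15**
- Reactants: 10 (1.3 equiv), (2S)‑2‑(2‑iodoethyl)chroman; 17, vinyl iodide
- Product: 18, (2R)‑2‑[(3E,7E,9R)‑9‑(tert‑butyldimethylsilyloxy)‑4,8,12‑trimethyltrideca‑3,7,11‑trien‑1‑yl]‑2,8‑dimethyl‑6‑(triisopropylsilyloxy)chroman
- Conditions: 10, t‑BuLi (2.1 equiv), Et2O, −78 °C; B‑OMe‑9‑BBN, THF, −78 °C → rt; then 17, Pd(dppf)Cl2 (5 mol %), AsPh3 (10 mol %), 3 M aq K3PO4, DMF, rt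
- Reagents that add atoms: none
- Why: Li–I exchange and trapping give the alkyl borinate; B‑alkyl Suzuki–Miyaura coupling forms C2'–C3' with retention of the vinyl iodide geometry (3'E). The C2 descriptor changes from S to R only because CIP priorities change.

**Step 16**
- Reactants: 18
- Product: 19, sargachromanol C, (2R)‑2‑[(3E,7E,9R)‑9‑hydroxy‑4,8,12‑trimethyltrideca‑3,7,11‑trien‑1‑yl]‑2,8‑dimethylchroman‑6‑ol
- Conditions: TBAF (3 equiv, buffered with AcOH), degassed THF, 0 °C → rt, under Ar; NH4Cl work-up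
- Reagents that add atoms: none
- Why: Fluoride-mediated desilylation removes the aryl TIPS and the secondary TBS ethers; no stereocentre or alkene is affected, and air is excluded to protect the 6‑chromanol.

## Compound list

1 | o‑cresol | Cc1ccccc1O | starting material
2 | 2‑bromo‑6‑methylphenol | Cc1cccc(Br)c1O | intermediate
3 | 4‑bromo‑2‑methylbut‑1‑ene | C=C(C)CCBr | starting material
4 | 2‑methyl‑6‑(3‑methylbut‑3‑en‑1‑yl)phenol | C=C(C)CCc1cccc(C)c1O | intermediate
5 | 2‑methyl‑6‑(3‑methylbut‑3‑en‑1‑yl)‑1,4‑benzoquinone | CC1=CC(=O)C=C(CCC(C)=C)C1=O | intermediate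
6 | 2‑methyl‑6‑(3‑methylbut‑3‑en‑1‑yl)benzene‑1,4‑diol | C=C(C)CCc1cc(O)cc(C)c1O | intermediate
7 | 2‑methyl‑6‑(3‑methylbut‑3‑en‑1‑yl)‑4‑(triisopropylsilyloxy)phenol | C=C(C)CCc1cc(O[Si](C(C)C)(C(C)C)C(C)C)cc(C)c1O | intermediate
8 | methyl 2‑[(2S)‑2,8‑dimethyl‑6‑(TIPS‑oxy)chroman‑2‑yl]acetate | COC(=O)C[C@]1(C)CCc2cc(O[Si](C(C)C)(C(C)C)C(C)C)cc(C)c2O1 | intermediate
9 | 2‑[(2S)‑2,8‑dimethyl‑6‑(TIPS‑oxy)chroman‑2‑yl]ethanol | OCC[C@]1(C)CCc2cc(O[Si](C(C)C)(C(C)C)C(C)C)cc(C)c2O1 | intermediate
10 | (2S)‑2‑(2‑iodoethyl)‑2,8‑dimethyl‑6‑(TIPS‑oxy)chroman | ICC[C@]1(C)CCc2cc(O[Si](C(C)C)(C(C)C)C(C)C)cc(C)c2O1 | intermediate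
11 | pent‑4‑yn‑1‑ol | C#CCCCO | starting material
12 | (4E)‑5‑iodo‑4‑methylpent‑4‑en‑1‑ol | OCCC/C(C)=C/I | intermediate
13 | (4E)‑5‑iodo‑4‑methylpent‑4‑enal | O=CCC/C(C)=C/I | intermediate
14 | (2E,6E)‑7‑iodo‑2,6‑dimethylhepta‑2,6‑dienal | O=C/C(C)=C/CC/C(C)=C/I | intermediate
15 | (4R,5E,9E)‑10‑iodo‑5,9‑dimethyldeca‑1,5,9‑trien‑4‑ol | C=CC[C@@H](O)/C(C)=C/CC/C(C)=C/I | intermediate
16 | (5R,6E,10E)‑11‑iodo‑2,6,10‑trimethylundeca‑2,6,10‑trien‑5‑ol | CC(C)=CC[C@@H](O)/C(C)=C/CC/C(C)=C/I | intermediate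
17 | TBS ether of 16 | CC(C)=CC[C@@H](O[Si](C)(C)C(C)(C)C)/C(C)=C/CC/C(C)=C/I | intermediate
18 | 9'‑O‑TBS, 6‑O‑TIPS sargachromanol C | CC(C)=CC[C@@H](O[Si](C)(C)C(C)(C)C)/C(C)=C/CC/C(C)=C/CC[C@]1(C)CCc2cc(O[Si](C(C)C)(C(C)C)C(C)C)cc(C)c2O1 | intermediate
19 | sargachromanol C | CC(C)=CC[C@@H](O)/C(C)=C/CC/C(C)=C/CC[C@]1(C)CCc2cc(O)cc(C)c2O1 | target

## Summary

- Total step count: 16
- Longest linear sequence: 10 (steps 1–8, 15, 16 from o‑cresol). The side-chain branch is 6 steps plus the 2 shared steps.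

**Three steps most likely to fail, with fallbacks**

1. **Step 6 (enantioselective Wacker/carbonylation; ee, yield, or oxidation of the electron-rich phenol).** Fallback: set C2 by intramolecular Pd(0)-catalysed asymmetric allylic etherification (Trost-type) of the phenol allylic carbonate ArCH2CH2C(CH3)=CHCH2OCO2Me to give the (S)‑2‑vinylchroman. 9‑BBN hydroboration of the vinyl group then gives the B‑alkyl partner for step 15 directly, with no ester or iodide needed.
2. **Step 15 (Li–I exchange then B‑alkyl Suzuki; the γ‑aryloxy alkyllithium may undergo 1,3‑elimination, or the boronate may transfer slowly).** Fallback: reverse the polarity. Lithiate vinyl iodide 17 (t‑BuLi), convert it to the alkenyl cuprate, and alkylate it with the primary triflate made from alcohol 9, so that no alkyl organometallic is generated on the chroman fragment.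
3. **Step 2 (Negishi coupling of a free ortho-bromophenol with a homoallylzinc; protonation or β‑H elimination).** Fallback: Mg‑mediated ortho-formylation of o‑cresol (MgCl2, Et3N, paraformaldehyde), aldol condensation with acetone, conjugate reduction of the enone, and Wittig methylenation of the methyl ketone. This reaches 4 without a cross-coupling and also makes step 1 unnecessary.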